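**Plan**

1. Locants: side-chain carbons are C1'–C14' counted from the naphthalene (methyls on C3', C7', C11'); cyclopentane ring C1 carries this chain and ring C3 carries the 6-methylheptan-2-yl tail. Retrosynthesis: the quinone is carried as its 1,4-dimethoxynaphthalene, and the C2'–C3' bond is cut by a lithiation–borylation between the α-lithiated 2-arylethyl benzoate 7 (fragment 1) and the C3' secondary boronic ester 41 of the whole side chain (fragment 2); boron is removed afterwards.
2. Feature that makes this possible: the saturated C2'H2–C3'H(CH3) junction two carbons out from the naphthalene ring. C3' is a methyl-bearing secondary carbon that can sit on boron and migrate with retention; C2' is a methylene that can be carried as an O-substituted carbenoid and end as CH2; the fully substituted C2/C3 positions of the dimethoxynaphthalene leave no ring C–H beside OMe.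
3. Fragment 2 is cut at C7'–C8' (same boron chemistry, C5 unit 14), at C13'–C14' (copper-catalysed Grignard coupling with (R)-citronellyl bromide) and twice in the tail (methyl, then isohexyl, onto the exocyclic carbon of the ring arm).
4. Forward order: cyclopentane core 15 → C8'–C14' chain → tail → C3'–C7' unit → boron at C3' → union with fragment 1 → protodeboronation → oxidation to the quinone.
5. Stereochemistry: the cis ring centres come from the desymmetrised half-ester 15; C11' from (R)-citronellyl bromide; the tail centre, C7' and C3' from sparteine-controlled lithiation of triisopropylbenzoates followed by stereospecific 1,2-shifts (retention at the migrating carbon, inversion at the carbenoid carbon).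

Key step: step 21

Assumption: 15 is bought as the single (1S,3R) enantiomer (the half-ester from enzymatic desymmetrisation of the meso diester). The boron-bearing carbons formed under TMEDA in steps 14, 18 and 21 are epimer mixtures that later become CH2 groups, so their SMILES leave that centre undefined.
Abbreviations: TIBCl = 2,4,6-triisopropylbenzoyl chloride; MeBpin = 2,4,4,5,5-pentamethyl-1,3,2-dioxaborolane.

**Fragment 1**

Step 1
Reactants: 1 menadione (2-methylnaphthalene-1,4-dione)
Product: 3 1,4-dimethoxy-2-methylnaphthalene, via menadiol 2 (not isolated)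
Conditions: Na2S2O4, n-Bu4NBr (cat.), THF/H2O, rt; then aq KOH, Me2SO4, rt
Reagents that add atoms: dimethyl sulfate, COS(=O)(=O)OC
Why: Reductive methylation (dithionite reduction to the hydroquinone, then double Williamson O-methylation under phase transfer) masks the quinone as a base-stable arene.

Step 2
Reactants: 3 1,4-dimethoxy-2-methylnaphthalene
Product: 4 2-bromo-1,4-dimethoxy-3-methylnaphthalene
Conditions: Br2, CH2Cl2, 0 °C
Reagents that add atoms: bromine, BrBr
Why: Electrophilic aromatic bromination should go to C3, the only free position of the ring activated by both methoxy groups.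

Step 3
Reactants: 4 2-bromo-1,4-dimethoxy-3-methylnaphthalene
Product: 6 2-(1,4-dimethoxy-3-methylnaphthalen-2-yl)ethan-1-ol, via aryllithium 5 (not isolated)
Conditions: n-BuLi, THF, −78 °C; then oxirane, BF3·OEt2, −78 °C → rt
Reagents that add atoms: oxirane, C1CO1
Why: Bromine–lithium exchange followed by Lewis acid-assisted epoxide opening by the aryllithium installs C1' and C2' as a 2-hydroxyethyl arm.

Step 4
Reactants: 6 2-(1,4-dimethoxy-3-methylnaphthalen-2-yl)ethan-1-ol
Product: 7 2-(1,4-dimethoxy-3-methylnaphthalen-2-yl)ethyl 2,4,6-triisopropylbenzoate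
Conditions: TIBCl, pyridine, DMAP (cat.), CH2Cl2, 40 °C
Reagents that add atoms: 2,4,6-triisopropylbenzoyl chloride, CC(C)c1cc(C(C)C)c(C(Cl)=O)c(C(C)C)c1
Why: Acylation of the primary alcohol (nucleophilic acyl substitution) gives the hindered benzoate that directs α-lithiation and later serves as leaving group.

**Small building blocks**

Step 5
Reactants: 8 4-methylpentan-1-ol
Product: 9 4-methylpentyl 2,4,6-triisopropylbenzoate
Conditions: TIBCl, pyridine, DMAP (cat.), CH2Cl2, 40 °C
Reagents that add atoms: 2,4,6-triisopropylbenzoyl chloride, CC(C)c1cc(C(C)C)c(C(Cl)=O)c(C(C)C)c1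
Why: Acylation of the primary alcohol gives the benzoate that will deliver the isohexyl tail as an α-oxy carbenoid.

Step 6
Reactants: 10 pentane-1,5-diol
Product: 11 pentane-1,5-diyl bis(2,4,6-triisopropylbenzoate)
Conditions: TIBCl (2.2 equiv), pyridine, DMAP (cat.), CH2Cl2, 40 °C
Reagents that add atoms: 2,4,6-triisopropylbenzoyl chloride, CC(C)c1cc(C(C)C)c(C(Cl)=O)c(C(C)C)c1
Why: Double acylation gives a symmetric C5 unit whose two ends will be used one after the other as carbenoid carbons.

Step 7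
Reactants: 11 pentane-1,5-diyl bis(2,4,6-triisopropylbenzoate)
Product: 14 (5R)-5-(4,4,5,5-tetramethyl-1,3,2-dioxaborolan-2-yl)hexyl 2,4,6-triisopropylbenzoate, via lithiated benzoate 12 (not isolated), via boronate complex 13 (not isolated)
Conditions: 11 (3 equiv), s-BuLi (1 equiv), (+)-sparteine, Et2O, −78 °C; MeBpin, −78 °C; then 35 °C
Reagents that add atoms: MeBpin, CB1OC(C)(C)C(C)(C)O1
Why: Lithiation–borylation: (+)-sparteine-directed removal of the pro-R proton of one O–CH2 group, borylation with retention and 1,2-migration of methyl with inversion set the future C7', while the excess of symmetric diester should suppress reaction at both ends.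

**Fragment 2**

Step 8
Reactants: 15 (1S,3R)-3-(methoxycarbonyl)cyclopentane-1-carboxylic acid
Product: 16 methyl (1R,3S)-3-(hydroxymethyl)cyclopentane-1-carboxylate
Conditions: BH3·SMe2, THF, 0 °C → rt
Reagents that add atoms: none
Why: Chemoselective borane reduction of the carboxylic acid leaves the methyl ester and both ring stereocentres untouched.

Step 9
Reactants: 16 methyl (1R,3S)-3-(hydroxymethyl)cyclopentane-1-carboxylate
Product: 17 methyl (1R,3S)-3-{[(2,4,6-triisopropylbenzoyl)oxy]methyl}cyclopentane-1-carboxylate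
Conditions: TIBCl, pyridine, DMAP (cat.), CH2Cl2, 40 °C
Reagents that add atoms: 2,4,6-triisopropylbenzoyl chloride, CC(C)c1cc(C(C)C)c(C(Cl)=O)c(C(C)C)c1
Why: Acylation under non-alkoxide conditions marks the ring-C3 arm as the later carbenoid site and avoids lactonisation onto the cis ester.

Step 10
Reactants: 17 methyl (1R,3S)-3-{[(2,4,6-triisopropylbenzoyl)oxy]methyl}cyclopentane-1-carboxylate
Product: 18 [(1S,3R)-3-(hydroxymethyl)cyclopentyl]methyl 2,4,6-triisopropylbenzoate
Conditions: LiBH4, MeOH (1 equiv), THF, 0 °C → rt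
Reagents that add atoms: none
Why: Hydride reduction takes the unhindered methyl ester to the primary alcohol (future C14'), the triisopropylbenzoate being too shielded to react.

Step 11
Reactants: 18 [(1S,3R)-3-(hydroxymethyl)cyclopentyl]methyl 2,4,6-triisopropylbenzoate
Product: 19 [(1S,3R)-3-(iodomethyl)cyclopentyl]methyl 2,4,6-triisopropylbenzoate
Conditions: I2, PPh3, imidazole, CH2Cl2, 0 °C → rt
Reagents that add atoms: iodine, II
Why: Appel-type iodination of the primary alcohol proceeds at a carbon that is not stereogenic, so the ring centres are safe.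

Step 12
Reactants: 19 [(1S,3R)-3-(iodomethyl)cyclopentyl]methyl 2,4,6-triisopropylbenzoate; 20 (R)-citronellyl bromide ((6R)-8-bromo-2,6-dimethyloct-2-ene)
Product: 22 {(1S,3R)-3-[(4S)-4,8-dimethylnon-7-en-1-yl]cyclopentyl}methyl 2,4,6-triisopropylbenzoate, via Grignard reagent 21 (not isolated)
Conditions: 20, Mg, THF, 40 °C; then 19, Li2CuCl4 (cat.), THF, −20 °C → rt
Reagents that add atoms: none
Why: Copper-catalysed sp3–sp3 Grignard cross-coupling (Kochi type) forms C13'–C14' and brings in C11' from the chiral pool, the hindered benzoate being inert to the Grignard reagent.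

Step 13
Reactants: 22 {(1S,3R)-3-[(4S)-4,8-dimethylnon-7-en-1-yl]cyclopentyl}methyl 2,4,6-triisopropylbenzoate
Product: 25 2-[(1S)-1-{(1S,3R)-3-[(4S)-4,8-dimethylnon-7-en-1-yl]cyclopentyl}ethyl]-4,4,5,5-tetramethyl-1,3,2-dioxaborolane, via lithiated benzoate 23 (not isolated), via boronate complex 24 (not isolated)
Conditions: s-BuLi, (−)-sparteine, Et2O, −78 °C; MeBpin, −78 °C; then 35 °C
Reagents that add atoms: MeBpin, CB1OC(C)(C)C(C)(C)O1
Why: Lithiation–borylation: (−)-sparteine-directed removal of the pro-S proton gives the (S)-organolithium, MeBpin borylates with retention and methyl migrates with inversion as the benzoate leaves, which sets the tail stereocentre beside the ring under reagent control.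

Step 14
Reactants: 25 2-[(1S)-1-{(1S,3R)-3-[(4S)-4,8-dimethylnon-7-en-1-yl]cyclopentyl}ethyl]-4,4,5,5-tetramethyl-1,3,2-dioxaborolane; 9 4-methylpentyl 2,4,6-triisopropylbenzoate
Product: 28 2-[(2R)-2-{(1S,3R)-3-[(4S)-4,8-dimethylnon-7-en-1-yl]cyclopentyl}-6-methylheptan-3-yl]-4,4,5,5-tetramethyl-1,3,2-dioxaborolane (both epimers at heptane C3), via lithiated benzoate 26 (not isolated), via boronate complex 27 (not isolated)
Conditions: 9, s-BuLi, TMEDA, Et2O, −78 °C; then 25, −78 °C; then 35 °C
Reagents that add atoms: none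
Why: Lithiation–borylation homologation: the racemic α-lithiated benzoate adds to boron and the methyl-bearing exocyclic carbon migrates with retention (1,2-metallate rearrangement), which attaches the isohexyl tail.

Step 15
Reactants: 28 the tail boronic ester from step 14
Product: 30 (4S)-4-methyl-7-{(1R,3S)-3-[(2R)-6-methyl-3-(4,4,5,5-tetramethyl-1,3,2-dioxaborolan-2-yl)heptan-2-yl]cyclopentyl}heptan-1-ol, via ozonide 29 (not isolated)
Conditions: O3, CH2Cl2/MeOH, −78 °C; then NaBH4, −78 °C → rt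
Reagents that add atoms: ozone, [O-][O+]=O
Why: Ozonolysis of the trisubstituted alkene with reductive work-up gives the primary alcohol at C8', and an alkyl pinacol boronate should tolerate ozone at −78 °C and borohydride.

Step 16
Reactants: 30 the C8' alcohol from step 15
Product: 31 (4S)-4-methyl-7-{(1R,3S)-3-[(2R)-6-methyl-3-(4,4,5,5-tetramethyl-1,3,2-dioxaborolan-2-yl)heptan-2-yl]cyclopentyl}heptyl 2,4,6-triisopropylbenzoate
Conditions: TIBCl, pyridine, DMAP (cat.), CH2Cl2, 40 °C
Reagents that add atoms: 2,4,6-triisopropylbenzoyl chloride, CC(C)c1cc(C(C)C)c(C(Cl)=O)c(C(C)C)c1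
Why: Acylation turns C8' into the next carbenoid site before the radical step, so that no alkene or free hydroxyl is present there.

Step 17
Reactants: 31 the benzoate from step 16
Product: 33 (4S)-4-methyl-7-{(1R,3S)-3-[(2R)-6-methylheptan-2-yl]cyclopentyl}heptyl 2,4,6-triisopropylbenzoate, via phenylboronate complex 32 (not isolated)
Conditions: PhLi, THF, −78 → 0 °C; then [Ir(dF(CF3)ppy)2(dtbbpy)]PF6 (2 mol %), PhSH, MeOH/acetone, blue LEDs, rt
Reagents that add atoms: none
Why: Radical protodeboronation: PhLi forms an arylboronate that the excited photocatalyst oxidises to a secondary alkyl radical, which takes hydrogen from thiophenol, so the boron helper in the tail is replaced by H without touching the neighbouring stereocentre.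

Step 18
Reactants: 33 the benzoate from step 17; 14 (5R)-5-(4,4,5,5-tetramethyl-1,3,2-dioxaborolan-2-yl)hexyl 2,4,6-triisopropylbenzoate
Product: 36 (5R,9S)-5,9-dimethyl-12-{(1R,3S)-3-[(2R)-6-methylheptan-2-yl]cyclopentyl}-6-(4,4,5,5-tetramethyl-1,3,2-dioxaborolan-2-yl)dodecyl 2,4,6-triisopropylbenzoate (both epimers at C6), via lithiated benzoate 34 (not isolated), via boronate complex 35 (not isolated)
Conditions: 33, s-BuLi (0.95 equiv), TMEDA, Et2O, −78 °C; then 14 (1.3 equiv), −78 °C; then 35 °C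
Reagents that add atoms: none
Why: Lithiation–borylation homologation: the lithiated C8' adds to boron of 14 and the methyl-bearing C7' migrates with retention as the benzoate leaves, which joins the C5 unit and carries its stereocentre into the chain.

Step 19
Reactants: 36 the C8' boronic ester from step 18
Product: 38 (5S,9R)-5,9-dimethyl-12-{(1R,3S)-3-[(2R)-6-methylheptan-2-yl]cyclopentyl}dodecyl 2,4,6-triisopropylbenzoate, via phenylboronate complex 37 (not isolated)
Conditions: PhLi, THF, −78 → 0 °C; then [Ir(dF(CF3)ppy)2(dtbbpy)]PF6 (2 mol %), PhSH, MeOH/acetone, blue LEDs, rt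
Reagents that add atoms: none
Why: Radical protodeboronation as in step 17 turns the boron-bearing C8' into CH2, the hindered benzoate at C3' being inert to PhLi.

Step 20
Reactants: 38 the benzoate from step 19
Product: 41 2-[(2S,6R,10R)-6,10-dimethyl-13-{(1R,3S)-3-[(2R)-6-methylheptan-2-yl]cyclopentyl}tridecan-2-yl]-4,4,5,5-tetramethyl-1,3,2-dioxaborolane, via lithiated benzoate 39 (not isolated), via boronate complex 40 (not isolated)
Conditions: s-BuLi, (−)-sparteine, Et2O, −78 °C; MeBpin, −78 °C; then 35 °C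
Reagents that add atoms: MeBpin, CB1OC(C)(C)C(C)(C)O1
Why: Lithiation–borylation as in step 13: (−)-sparteine removes the pro-S proton at C3', MeBpin borylates with retention and methyl migrates with inversion, which gives the (S)-configured secondary boronic ester that becomes C3'.

**Union and end game**

Step 21
Reactants: 7 2-(1,4-dimethoxy-3-methylnaphthalen-2-yl)ethyl 2,4,6-triisopropylbenzoate (fragment 1); 41 the C3' boronic ester (fragment 2)
Product: 44 2-[(3S,7S,11R)-1-(1,4-dimethoxy-3-methylnaphthalen-2-yl)-3,7,11-trimethyl-14-{(1R,3S)-3-[(2R)-6-methylheptan-2-yl]cyclopentyl}tetradecan-2-yl]-4,4,5,5-tetramethyl-1,3,2-dioxaborolane (both epimers at C2), via lithiated benzoate 42 (not isolated), via boronate complex 43 (not isolated)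
Conditions: 7 (1.4 equiv), s-BuLi (1.3 equiv), TMEDA, Et2O, −78 °C; then 41 (1.0 equiv), −78 °C; then 35 °C
Reagents that add atoms: none
Why: TMEDA-complexed s-BuLi, held by the benzoate carbonyl, removes a proton from the O–CH2 carbon (C2') of 7 to give the dipole-stabilised α-oxy organolithium 42, which adds to boron of 41 to give the tetracoordinate boronate 43; on warming, C3' shifts from boron to C2' anti-periplanar to the departing triisopropylbenzoate (1,2-metallate rearrangement), which forms the C2'–C3' bond and joins fragments 1 and 2. The closest known reaction type is the lithiation–borylation homologation of secondary alkyl pinacol boronic esters with α-lithiated primary alkyl 2,4,6-triisopropylbenzoates (a Matteson-type homologation). No ring is closed. The migrating C3' keeps its configuration because the shift is a concerted, stereoretentive 1,2-migration, so the (3'S) centre of the target follows from the boron-bearing stereocentre of 41; the new boron-bearing C2' forms as both epimers under TMEDA, which does not matter because step 22 turns it into CH2. The step needs deprotonation at O–CH2 and not at the benzylic C1'H2, the ring methyl or a peri C–H: carbonyl-directed (complex-induced proximity) lithiation favours the α-oxygen position, the two ortho substituents (OMe and CH3) hold the side chain out of the ring plane so that the C1'–H bonds overlap poorly with the π system, and the substituted ring has no C–H beside OMe. Single homologation is expected because the carbenoid is bound as boronate at −78 °C and any excess decomposes before the hindered secondary boronic ester 44 is released.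

Step 22
Reactants: 44 the C2' boronic ester from step 21
Product: 46 1,4-dimethoxy-2-methyl-3-[(3S,7S,11R)-3,7,11-trimethyl-14-{(1R,3S)-3-[(2R)-6-methylheptan-2-yl]cyclopentyl}tetradecyl]naphthalene, via phenylboronate complex 45 (not isolated)
Conditions: PhLi, THF, −78 → 0 °C; then [Ir(dF(CF3)ppy)2(dtbbpy)]PF6 (2 mol %), PhSH, MeOH/acetone, blue LEDs, rt
Reagents that add atoms: none
Why: Radical protodeboronation removes the boron helper from C2', the boronate being far easier to oxidise than the dimethoxynaphthalene and the radical at C2' leaving C3' untouched.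

Step 23
Reactants: 46 the dimethoxynaphthalene from step 22
Product: 47 2-methyl-3-[(3S,7S,11R)-3,7,11-trimethyl-14-{(1R,3S)-3-[(2R)-6-methylheptan-2-yl]cyclopentyl}tetradecyl]naphthalene-1,4-dione
Conditions: (NH4)2Ce(NO3)6, MeCN/CH2Cl2/H2O, 0 °C
Reagents that add atoms: water, O
Why: Oxidative demethylation (two single-electron oxidations of the electron-rich ring, attack of water at the methoxy-bearing carbons and loss of methanol) should unveil the 1,4-quinone while the saturated side chain stays inert.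

**Compound list**

1 | menadione (2-methylnaphthalene-1,4-dione) | CC1=CC(=O)c2ccccc2C1=O | starting material
2 | menadiol (2-methylnaphthalene-1,4-diol) | Oc1c(C)cc(O)c2ccccc12 | intermediate
3 | 1,4-dimethoxy-2-methylnaphthalene | COc1c(C)cc(OC)c2ccccc12 | intermediate
4 | 2-bromo-1,4-dimethoxy-3-methylnaphthalene | COc1c(C)c(Br)c(OC)c2ccccc12 | intermediate
5 | (1,4-dimethoxy-3-methylnaphthalen-2-yl)lithium | COc1c(C)c([Li])c(OC)c2ccccc12 | intermediate
6 | 2-(1,4-dimethoxy-3-methylnaphthalen-2-yl)ethan-1-ol | COc1c(C)c(CCO)c(OC)c2ccccc12 | intermediate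
7 | 2-(1,4-dimethoxy-3-methylnaphthalen-2-yl)ethyl 2,4,6-triisopropylbenzoate (fragment 1) | COc1c(C)c(CCOC(=O)c2c(C(C)C)cc(C(C)C)cc2C(C)C)c(OC)c2ccccc12 | intermediate
8 | 4-methylpentan-1-ol | CC(C)CCCO | starting material
9 | 4-methylpentyl 2,4,6-triisopropylbenzoate | CC(C)CCCOC(=O)c1c(C(C)C)cc(C(C)C)cc1C(C)C | intermediate
10 | pentane-1,5-diol | OCCCCCO | starting material
11 | pentane-1,5-diyl bis(2,4,6-triisopropylbenzoate) | CC(C)c1cc(C(C)C)c(C(=O)OCCCCCOC(=O)c2c(C(C)C)cc(C(C)C)cc2C(C)C)c(C(C)C)c1 | intermediate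
12 | (1R)-1-lithio derivative of 11 (one O–CH carbon lithiated; (+)-sparteine complex) | CC(C)c1cc(C(C)C)c(C(=O)OCCCC[C@@H]([Li])OC(=O)c2c(C(C)C)cc(C(C)C)cc2C(C)C)c(C(C)C)c1 | intermediate
13 | lithium methylboronate complex from 12 and MeBpin | [Li+].CC(C)c1cc(C(C)C)c(C(=O)OCCCC[C@@H]([B-]2(C)OC(C)(C)C(C)(C)O2)OC(=O)c2c(C(C)C)cc(C(C)C)cc2C(C)C)c(C(C)C)c1 | intermediate
14 | (5R)-5-(4,4,5,5-tetramethyl-1,3,2-dioxaborolan-2-yl)hexyl 2,4,6-triisopropylbenzoate | CC(C)c1cc(C(C)C)c(C(=O)OCCCC[C@@H](C)B2OC(C)(C)C(C)(C)O2)c(C(C)C)c1 | intermediate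
15 | (1S,3R)-3-(methoxycarbonyl)cyclopentane-1-carboxylic acid | COC(=O)[C@@H]1CC[C@H](C(=O)O)C1 | starting material
16 | methyl (1R,3S)-3-(hydroxymethyl)cyclopentane-1-carboxylate | COC(=O)[C@@H]1CC[C@H](CO)C1 | intermediate
17 | methyl (1R,3S)-3-{[(2,4,6-triisopropylbenzoyl)oxy]methyl}cyclopentane-1-carboxylate | COC(=O)[C@@H]1CC[C@H](COC(=O)c2c(C(C)C)cc(C(C)C)cc2C(C)C)C1 | intermediate
18 | [(1S,3R)-3-(hydroxymethyl)cyclopentyl]methyl 2,4,6-triisopropylbenzoate | OC[C@@H]1CC[C@H](COC(=O)c2c(C(C)C)cc(C(C)C)cc2C(C)C)C1 | intermediate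
19 | [(1S,3R)-3-(iodomethyl)cyclopentyl]methyl 2,4,6-triisopropylbenzoate | IC[C@@H]1CC[C@H](COC(=O)c2c(C(C)C)cc(C(C)C)cc2C(C)C)C1 | intermediate
20 | (R)-citronellyl bromide ((6R)-8-bromo-2,6-dimethyloct-2-ene) | CC(C)=CCC[C@@H](C)CCBr | starting material
21 | (R)-citronellylmagnesium bromide | CC(C)=CCC[C@@H](C)CC[Mg]Br | intermediate
22 | {(1S,3R)-3-[(4S)-4,8-dimethylnon-7-en-1-yl]cyclopentyl}methyl 2,4,6-triisopropylbenzoate | CC(C)=CCC[C@@H](C)CCC[C@@H]1CC[C@H](COC(=O)c2c(C(C)C)cc(C(C)C)cc2C(C)C)C1 | intermediate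
23 | (S)-α-lithio derivative of 22 (lithium on the O-bearing exocyclic carbon; (−)-sparteine complex) | CC(C)=CCC[C@@H](C)CCC[C@@H]1CC[C@H]([C@H]([Li])OC(=O)c2c(C(C)C)cc(C(C)C)cc2C(C)C)C1 | intermediate
24 | lithium methylboronate complex from 23 and MeBpin | [Li+].CC(C)=CCC[C@@H](C)CCC[C@@H]1CC[C@H]([C@H]([B-]2(C)OC(C)(C)C(C)(C)O2)OC(=O)c2c(C(C)C)cc(C(C)C)cc2C(C)C)C1 | intermediate
25 | 2-[(1S)-1-{(1S,3R)-3-[(4S)-4,8-dimethylnon-7-en-1-yl]cyclopentyl}ethyl]-4,4,5,5-tetramethyl-1,3,2-dioxaborolane | CC(C)=CCC[C@@H](C)CCC[C@@H]1CC[C@H]([C@H](C)B2OC(C)(C)C(C)(C)O2)C1 | intermediate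
26 | 1-lithio-4-methylpentyl 2,4,6-triisopropylbenzoate (racemic; TMEDA complex) | CC(C)CCC([Li])OC(=O)c1c(C(C)C)cc(C(C)C)cc1C(C)C | intermediate
27 | lithium boronate complex from 26 and 25 | [Li+].CC(C)=CCC[C@@H](C)CCC[C@@H]1CC[C@H]([C@H](C)[B-]2(OC(C)(C)C(C)(C)O2)C(CCC(C)C)OC(=O)c2c(C(C)C)cc(C(C)C)cc2C(C)C)C1 | intermediate
28 | 2-[(2R)-2-{(1S,3R)-3-[(4S)-4,8-dimethylnon-7-en-1-yl]cyclopentyl}-6-methylheptan-3-yl]-4,4,5,5-tetramethyl-1,3,2-dioxaborolane (both epimers at heptane C3) | CC(C)=CCC[C@@H](C)CCC[C@@H]1CC[C@H]([C@H](C)C(B2OC(C)(C)C(C)(C)O2)CCC(C)C)C1 | intermediate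
29 | ozonide (3,3-dimethyl-1,2,4-trioxolane) of 28 | CC1(C)OOC(CC[C@@H](C)CCC[C@@H]2CC[C@H]([C@H](C)C(B3OC(C)(C)C(C)(C)O3)CCC(C)C)C2)O1 | intermediate
30 | (4S)-4-methyl-7-{(1R,3S)-3-[(2R)-6-methyl-3-(4,4,5,5-tetramethyl-1,3,2-dioxaborolan-2-yl)heptan-2-yl]cyclopentyl}heptan-1-ol | OCCC[C@@H](C)CCC[C@@H]1CC[C@H]([C@H](C)C(B2OC(C)(C)C(C)(C)O2)CCC(C)C)C1 | intermediate
31 | 2,4,6-triisopropylbenzoate of 30 | CC(C)c1cc(C(C)C)c(C(=O)OCCC[C@@H](C)CCC[C@@H]2CC[C@H]([C@H](C)C(B3OC(C)(C)C(C)(C)O3)CCC(C)C)C2)c(C(C)C)c1 | intermediate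
32 | lithium phenylboronate complex of 31 | [Li+].CC(C)c1cc(C(C)C)c(C(=O)OCCC[C@@H](C)CCC[C@@H]2CC[C@H]([C@H](C)C([B-]3(c4ccccc4)OC(C)(C)C(C)(C)O3)CCC(C)C)C2)c(C(C)C)c1 | intermediate
33 | (4S)-4-methyl-7-{(1R,3S)-3-[(2R)-6-methylheptan-2-yl]cyclopentyl}heptyl 2,4,6-triisopropylbenzoate | CC(C)c1cc(C(C)C)c(C(=O)OCCC[C@@H](C)CCC[C@@H]2CC[C@H]([C@H](C)CCCC(C)C)C2)c(C(C)C)c1 | intermediate
34 | 1-lithio derivative of 33 (lithium on the O-bearing carbon C8'; TMEDA complex) | CC(C)c1cc(C(C)C)c(C(=O)OC([Li])CC[C@@H](C)CCC[C@@H]2CC[C@H]([C@H](C)CCCC(C)C)C2)c(C(C)C)c1 | intermediate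
35 | lithium boronate complex from 34 and 14 | [Li+].CC(C)c1cc(C(C)C)c(C(=O)OCCCC[C@@H](C)[B-]2(OC(C)(C)C(C)(C)O2)C(OC(=O)c2c(C(C)C)cc(C(C)C)cc2C(C)C)CC[C@@H](C)CCC[C@@H]2CC[C@H]([C@H](C)CCCC(C)C)C2)c(C(C)C)c1 | intermediate
36 | (5R,9S)-5,9-dimethyl-12-{(1R,3S)-3-[(2R)-6-methylheptan-2-yl]cyclopentyl}-6-(4,4,5,5-tetramethyl-1,3,2-dioxaborolan-2-yl)dodecyl 2,4,6-triisopropylbenzoate (both epimers at C6) | CC(C)c1cc(C(C)C)c(C(=O)OCCCC[C@@H](C)C(B2OC(C)(C)C(C)(C)O2)CC[C@@H](C)CCC[C@@H]2CC[C@H]([C@H](C)CCCC(C)C)C2)c(C(C)C)c1 | intermediate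
37 | lithium phenylboronate complex of 36 | [Li+].CC(C)c1cc(C(C)C)c(C(=O)OCCCC[C@@H](C)C([B-]2(c3ccccc3)OC(C)(C)C(C)(C)O2)CC[C@@H](C)CCC[C@@H]2CC[C@H]([C@H](C)CCCC(C)C)C2)c(C(C)C)c1 | intermediate
38 | (5S,9R)-5,9-dimethyl-12-{(1R,3S)-3-[(2R)-6-methylheptan-2-yl]cyclopentyl}dodecyl 2,4,6-triisopropylbenzoate | CC(C)c1cc(C(C)C)c(C(=O)OCCCC[C@@H](C)CCC[C@@H](C)CCC[C@@H]2CC[C@H]([C@H](C)CCCC(C)C)C2)c(C(C)C)c1 | intermediate
39 | (1S)-1-lithio derivative of 38 (lithium on the O-bearing carbon C3'; (−)-sparteine complex) | CC(C)c1cc(C(C)C)c(C(=O)O[C@@H]([Li])CCC[C@@H](C)CCC[C@@H](C)CCC[C@@H]2CC[C@H]([C@H](C)CCCC(C)C)C2)c(C(C)C)c1 | intermediate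
40 | lithium methylboronate complex from 39 and MeBpin | [Li+].CC(C)c1cc(C(C)C)c(C(=O)O[C@@H]([B-]2(C)OC(C)(C)C(C)(C)O2)CCC[C@@H](C)CCC[C@@H](C)CCC[C@@H]2CC[C@H]([C@H](C)CCCC(C)C)C2)c(C(C)C)c1 | intermediate
41 | 2-[(2S,6R,10R)-6,10-dimethyl-13-{(1R,3S)-3-[(2R)-6-methylheptan-2-yl]cyclopentyl}tridecan-2-yl]-4,4,5,5-tetramethyl-1,3,2-dioxaborolane (fragment 2) | CC1(C)OB(OC1(C)C)[C@@H](C)CCC[C@@H](C)CCC[C@@H](C)CCC[C@@H]2CC[C@H]([C@H](C)CCCC(C)C)C2 | intermediate
42 | 1-lithio derivative of 7 (lithium on the O-bearing carbon C2'; TMEDA complex) | COc1c(C)c(CC([Li])OC(=O)c2c(C(C)C)cc(C(C)C)cc2C(C)C)c(OC)c2ccccc12 | intermediate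
43 | lithium boronate complex from 42 and 41 | [Li+].COc1c(C)c(CC(OC(=O)c2c(C(C)C)cc(C(C)C)cc2C(C)C)[B-]2(OC(C)(C)C(C)(C)O2)[C@@H](C)CCC[C@@H](C)CCC[C@@H](C)CCC[C@@H]2CC[C@H]([C@H](C)CCCC(C)C)C2)c(OC)c2ccccc12 | intermediate
44 | 2-[(3S,7S,11R)-1-(1,4-dimethoxy-3-methylnaphthalen-2-yl)-3,7,11-trimethyl-14-{(1R,3S)-3-[(2R)-6-methylheptan-2-yl]cyclopentyl}tetradecan-2-yl]-4,4,5,5-tetramethyl-1,3,2-dioxaborolane (both epimers at C2) | COc1c(C)c(CC(B2OC(C)(C)C(C)(C)O2)[C@@H](C)CCC[C@@H](C)CCC[C@@H](C)CCC[C@@H]2CC[C@H]([C@H](C)CCCC(C)C)C2)c(OC)c2ccccc12 | intermediate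
45 | lithium phenylboronate complex of 44 | [Li+].COc1c(C)c(CC([B-]2(c3ccccc3)OC(C)(C)C(C)(C)O2)[C@@H](C)CCC[C@@H](C)CCC[C@@H](C)CCC[C@@H]2CC[C@H]([C@H](C)CCCC(C)C)C2)c(OC)c2ccccc12 | intermediate
46 | 1,4-dimethoxy-2-methyl-3-[(3S,7S,11R)-3,7,11-trimethyl-14-{(1R,3S)-3-[(2R)-6-methylheptan-2-yl]cyclopentyl}tetradecyl]naphthalene | COc1c(C)c(CC[C@@H](C)CCC[C@@H](C)CCC[C@@H](C)CCC[C@@H]2CC[C@H]([C@H](C)CCCC(C)C)C2)c(OC)c2ccccc12 | intermediate
47 | 2-methyl-3-[(3S,7S,11R)-3,7,11-trimethyl-14-{(1R,3S)-3-[(2R)-6-methylheptan-2-yl]cyclopentyl}tetradecyl]naphthalene-1,4-dione | CC1=C(CC[C@@H](C)CCC[C@@H](C)CCC[C@@H](C)CCC[C@@H]2CC[C@H]([C@H](C)CCCC(C)C)C2)C(=O)c2ccccc2C1=O | target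

**Totals and risks**

Total step count: 23. Longest linear sequence: 16 steps (15 → 47, steps 8–23).

Step 21 (key step): deprotonation may drift to the benzylic C1' methylene of 7, after which the benzoate would be lost by β-elimination, or the crowded boronate may revert before it rearranges. The fallback sets out from 41 and 3 and comes back at 44. Boronic ester 41 is homologated with LiCHCl2 (CH2Cl2, n-BuLi, THF, −100 °C; then ZnCl2, rt) to the α-chloro boronic ester F1, with retention at C3' (Matteson homologation). Compound 3 is chloromethylated (paraformaldehyde, HCl, AcOH) to the benzylic chloride F2, which is converted into the Grignard reagent F3 (Mg, THF, 0 °C). Addition of F3 to F1 and 1,2-migration of the arylmethyl group with loss of chloride should give 44. In this variant C2' arrives as a carbenoid on the boron side, so no deprotonation next to the arene is needed.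

Step 13: facial selectivity in the deprotonation may be eroded by a mismatched pairing between (−)-sparteine and the ring stereocentre beside the O–CH2 group. The fallback sets out from 22 and comes back at 25. The lithiated benzoate is trapped with Me3SnCl to give the configurationally stable stannane F4, which is freed of its minor epimer by chromatography. Tin–lithium exchange (n-BuLi, Et2O, −78 °C, retention) then regenerates 23 as a single epimer, and MeBpin leads through 24 to 25. Stereochemical purity is thus secured by separation at a stable stage and a stereoretentive exchange, not by the kinetic selectivity of the deprotonation alone.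

Step 22: formation of the phenylboronate at the crowded C2' boron may be incomplete, or photo-oxidation of the electron-rich arene may compete, so that the protodeboronation stalls. The fallback sets out from 44 and comes back at 46. Oxidation (NaBO3·4H2O, THF/H2O) gives the secondary alcohol F5, xanthate formation (NaH, CS2, MeI, THF) gives the xanthate F6, and Barton–McCombie deoxygenation (Bu3SnH, AIBN, toluene, 80 °C) should give 46.

**Further compounds**

F1 | step 21 | 2-[(2S,6S,10R)-1-chloro-2,6,10-trimethyl-13-{(1R,3S)-3-[(2R)-6-methylheptan-2-yl]cyclopentyl}tridecyl]-4,4,5,5-tetramethyl-1,3,2-dioxaborolane (both epimers at C1) | ClC(B1OC(C)(C)C(C)(C)O1)[C@@H](C)CCC[C@@H](C)CCC[C@@H](C)CCC[C@@H]1CC[C@H]([C@H](C)CCCC(C)C)C1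
F2 | step 21 | 2-(chloromethyl)-1,4-dimethoxy-3-methylnaphthalene | COc1c(C)c(CCl)c(OC)c2ccccc12
F3 | step 21 | [(1,4-dimethoxy-3-methylnaphthalen-2-yl)methyl]magnesium chloride | COc1c(C)c(C[Mg]Cl)c(OC)c2ccccc12
F4 | step 13 | (S)-{(1S,3R)-3-[(4S)-4,8-dimethylnon-7-en-1-yl]cyclopentyl}(trimethylstannyl)methyl 2,4,6-triisopropylbenzoate | CC(C)=CCC[C@@H](C)CCC[C@@H]1CC[C@H]([C@H]([Sn](C)(C)C)OC(=O)c2c(C(C)C)cc(C(C)C)cc2C(C)C)C1
F5 | step 22 | (3S,7S,11R)-1-(1,4-dimethoxy-3-methylnaphthalen-2-yl)-3,7,11-trimethyl-14-{(1R,3S)-3-[(2R)-6-methylheptan-2-yl]cyclopentyl}tetradecan-2-ol (both epimers at C2) | COc1c(C)c(CC(O)[C@@H](C)CCC[C@@H](C)CCC[C@@H](C)CCC[C@@H]2CC[C@H]([C@H](C)CCCC(C)C)C2)c(OC)c2ccccc12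
F6 | step 22 | O-alkyl S-methyl carbonodithioate (xanthate) of F5 | COc1c(C)c(CC(OC(=S)SC)[C@@H](C)CCC[C@@H](C)CCC[C@@H](C)CCC[C@@H]2CC[C@H]([C@H](C)CCCC(C)C)C2)c(OC)c2ccccc12
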